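All constants are assumed; no experiment stands behind them.

The easy mistake in this flask is to divide the G charge by the L charge, as if each L began a chain and each G reacted.

G 1.4 M; Z 0.420 M; L 10 mol%; time 20 min

- average number of monomer units in a chain (chains begun, living or dead) at 20 min
- part of the G that has reacted at 20 min

- two of one species on the left: rate k times its square, two consumed each time
- the average divides the monomer in chains by the number of chains begun, living and dead together
- run time (flask): 20 min

    G + Q → E + Q, rate k1*[Q]*[G] (k1 = 0.081 L mol⁻¹ s⁻¹)
    G + L → Q + E (k2 = 0.036 L mol⁻¹ s⁻¹)
    2 L → L2 (k3 = 0.11 L mol⁻¹ s⁻¹)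
    Q + Z → Q.Z (k4 = 0.0088 L mol⁻¹ s⁻¹)

We write g and z for the fractions of the G and Z charges left, and build the flask up in stages.

1. Take the main step by itself, with each L counted as a Q. Q is not consumed, so c heads for 100 % and the chain average is 10.0.

2. Add the coupling of L with itself. At the start, L goes to chains 1.6 times as fast as to coupling. With G held at its charge, integrating over the fall of L gives a chain share f = r·ln(1 + 1/r), where r is that ratio. So we reckon that 78.0 % of L begins chains. That makes chains 7.80 % of the G charge, and the average rises to 12.8.

3. Add Z. Dividing the rate of the main step by the rate at which Z is taken cancels Q, so g = z^S, leaving aside the G taken by L. Here S is the selectivity factor, the power that turns the fraction of Z left into the fraction of G left, and it is 9.20. The chains claim 26.0 % of the Z charge, so z ends at 74.0 % and g at 6.25 %. That gives c of 93.8 % and an average of 12.0.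

4. Speed: the half-life of Q against Z at its charge, 3.1 min, is shorter than the run, so we commit to these end values for 20 min.

The forecast gives 12.2 and 93.3 %, an average slightly above ours and a c slightly below ours, with the words “Z then slowly removes Q”.

The simulation gives 12.1 and 93.5 %.

In this flask z reads 75.1 % at 20.0 min, and raised to S it gives 7.14 %, against 6.53 % of G left. The neighbouring flask charges 0.10 M of Z, and there the same reckoning puts the chains at 1.09 of the Z charge, more than that charge. In that neighbour z reads 46 % at 20.0 min, and raised to S it gives 0.0818 %. The neighbour has 0.074 % of its G left, with an average of 13.0 and c of 99.9 %.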